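Between the coldest and the hottest flask the ring closure speeds up 11 times, more than the dimer step at 3.9 times, but the ring's loss to over-reaction product speeds up 9.8 times, so heat helps the ring at its making and costs it afterwards.

common to all: solid substrate 10 mM; activator 20.0 mM; time 1.5 min
- summer: temperature 110 °C
- spring: at 110 °C until 25 s, from then on at 140 °C
- dawn: temperature 140 °C
- dusk: temperature 125 °C

    starting material + activated form → open dimer (k1 = 2.9 M⁻¹ s⁻¹, Ea1 = 60.0 kJ mol⁻¹)
    solid substrate ⇌ starting material, rate k2*(cs2 - [starting material]) while solid is left; crystals form when [starting material] > cs2 (cs2 = 2.5 mM, k2 = 0.015 s⁻¹)
    starting material + activator → activated form (k3 = 0.76 M⁻¹ s⁻¹, Ea3 = 78.0 kJ mol⁻¹)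
    activated form → ring (k4 = 0.012 s⁻¹, Ea4 = 105 kJ mol⁻¹)
    ring → over-reaction product (k5 = 0.0016 s⁻¹, Ea5 = 100 kJ mol⁻¹)
    (constants at 110 °C)

- percentages count the solid substrate that a species holds: one open dimer counts as two
- solid, in amounts per volume of the solution: solid substrate
- the list of constants is for 110 °C, to be carried to other temperatures by the activation energies
- at the start none of the solid substrate is in solution
- what has only dissolved of solid substrate counts as not reacted

* the best flask by share of ring in all that became ring or open dimer or over-reaction product; "all alike" if 1.5 percentage points covers them all (summer / spring / dawn / dusk / all alike)
* share of ring in all that became ring or open dimer or over-reaction product, summer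
* share of ring in all that became ring or open dimer or over-reaction product, spring
* share of ring in all that became ring or open dimer or over-reaction product, dawn
* share of ring in all that became ring or open dimer or over-reaction product, dusk

The share asked for is the product of two fractions left: the kept fraction, ring over ring plus over-reaction product, and the route fraction, ring plus over-reaction product over these plus the dimer's material.

Step one, kept fraction, dawn. Ring is lost in dawn at 0.0156 s⁻¹. Ring made evenly through a run of time t, lost at first-order constant k, keeps on average one minus e to the power −kt, divided by kt; this even-making kept fraction is 53.7% for dawn, a floor so long as the making never slows. Making that grows in proportion to time is taken as the ceiling, 65.9%.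

Step two, route fraction. The activated form closes at k4 and meets starting material at k1 c(starting material), and each dimer counts twice, so the route fraction is k4 over k4 plus twice that term. Activator in excess makes activation pseudo-first-order, and even at its 110 °C pace it holds c(starting material) under 1.24 mM, below the solubility. The route floor for dawn is therefore 82.3%, and its ceiling is a whole route.

Step three, brackets. The estimated bracket for dawn runs from 44.2% to 65.9%. The bracket for summer, reckoned the same way, runs from 58.2% to 95.4%. The two overlap, the summer floor standing below the dawn ceiling, so this reckoning ranks neither.

Step four, the forecast. It goes further and says “Dusk is best”, giving 74% for dusk, 64.5% for summer, 57.5% for spring and 56% for dawn. Its dawn value stands above the dawn floor and below the dawn ceiling, and its summer value stands above the summer floor and below the summer ceiling.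

Step five, the result. The simulation gives dusk as best at 72.1%, with summer 64.5%, spring 57.7% and dawn 55.3%. Dawn at 1.50 min holds ring 12.9% and over-reaction product 9.04%, a kept fraction of 58.8%, above the floor of 53.7%. The same dawn flask read at 2.5 min has an even-making kept fraction of 38.6%, and it holds ring 16.3% and over-reaction product 23.0%, a kept fraction of 41.5%.

The constants are invented; the run is a simulation.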